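**Strategy.** Everything rests on opening ring C of the upper flavan (O1–C2–C3–C4–C4a–C8a) by a retro-[4+2]: because O1 is an aryl ether oxygen of ring A and C2 is benzylic, C2=O1–C8a=C4a can be an O-aryl oxocarbenium ion. A catalytic asymmetric oxa-Povarov reaction of this ion, released from a symmetric diaryl acetal by a chiral Brønsted acid, with ethyl vinyl ether (C3–C4) forms C2–C3 and C4–C4a together, sets C2 (S) and leaves a C4 ethoxy group. Its ionisation lets benzyl-protected (−)-epiafzelechin attack through C8 anti to the C2 aryl group (C4, R); hydrogenolysis follows.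

Key step: step 3

Assumption: (−)-epiafzelechin (2R,3R) is taken as purchasable from natural-product suppliers. Flavan numbering (O1, C2, C3, C4, C4a, C5–C8, C8a; rings A, B, C) is used for each unit.

**Step 1**
Reactants: 1 (−)-epiafzelechin, (2R,3R)-2-(4-hydroxyphenyl)chromane-3,5,7-triol
Product: 2 (2R,3R)-3,5,7-tris(benzyloxy)-2-[4-(benzyloxy)phenyl]chromane
Conditions: BnBr (4.5 equiv), NaH (4.5 equiv), Bu4NI (cat.), DMF, −20 °C → rt
Reagents that add atoms: benzyl bromide, BrCc1ccccc1
Why: Williamson O-benzylation of the three phenols and the C3 hydroxyl (the bromide is present before the base is added cold, so each phenoxide is trapped as it forms and base-induced opening of ring C, which would epimerise C2, is avoided); no stereocenter is formed or touched.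

**Step 2**
Reactants: 3 4-(benzyloxy)benzaldehyde; 4 3-(benzyloxy)phenol (2.2 equiv)
Product: 6 4-(benzyloxy)benzaldehyde bis[3-(benzyloxy)phenyl] acetal, via 4-(benzyloxy)benzal chloride 5 (not isolated)
Conditions: SOCl2 (3 equiv), DMF (cat.), CH2Cl2, 40 °C; evaporate; then 4, NaH (2.2 equiv), DMF, 0 °C → rt
Reagents that add atoms: thionyl chloride, ClS(=O)Cl (its chlorine atoms stand in 5 only and leave as chloride on the way to 6)
Why: DMF-catalysed deoxydichlorination of the electron-rich aldehyde gives benzal chloride 5, whose chlorides are displaced one after the other by the phenoxide through p-alkoxy-stabilised carbenium ions (SN1-type double O-alkylation, O- over C-attack being favoured by the sodium phenoxide in a dipolar aprotic solvent); no stereocenter is present.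

**Step 3**
Reactants: 6; 7 ethyl vinyl ether (3 equiv, added slowly)
Product: 10 (2S)-7-(benzyloxy)-2-[4-(benzyloxy)phenyl]-4-ethoxychromane (both C4 epimers), via O-aryl oxocarbenium ion 8 (not isolated), via ethoxycarbenium ion 9 (not isolated)
Conditions: chiral confined imidodiphosphorimidate Brønsted acid (IDPi; BINOL-derived, N-triflyl, 3,3'-aryl groups; the enantiomer that delivers (2S)-10; 5 mol %), toluene/CH2Cl2, −60 °C, 7 by syringe pump; Et3N quench
Reagents that add atoms: none
Why: Proposed new method: the chiral acid ionises the diaryl acetal to the (E)-O-aryl oxocarbenium ion 8, held as a contact ion pair inside the confined chiral anion; the β-carbon of the enol ether adds to C2 of this 2-oxonia-diene (C2=O1–C8a=C4a) to give cation 9, which closes onto arene carbon C4a and loses a proton that regenerates the acid, so C2–C3 and C4–C4a form in one catalytic operation. The closest known reaction types are the SnCl4-promoted (racemic) oxa-Povarov reaction of O-aryl oxocarbenium ions with alkenes, the chiral-phosphoric-acid Povarov reaction of N-aryl imines with vinyl ethers, and counteranion-directed Prins-type additions of olefins to oxocarbenium ions under confined acids; an enantioselective oxa-variant on an acyclic O-aryl oxocarbenium ion has not been shown. Ring C closes in a stepwise polar [4+2] whose second event is a 6-exo-trig Friedel–Crafts attack of C4a on the oxocarbenium carbon C4 (arene π-bond endocyclic). C2 (S) is set in the first C–C bond formation by the facial shielding of 8 by the catalyst anion (catalyst control; the sense of induction is fixed on the first run, the two antipodes of the acid giving opposite faces), while C4 forms as an epimer mixture that is deliberately left uncontrolled because it becomes planar in step 4. The step needs ortho-regioselective ring closure and clean generation of a single oxocarbenium ion: the benzyloxy group para to C4a makes that carbon the most nucleophilic and least hindered ortho position (the other ortho carbon lies between two oxygen substituents), and the symmetric diaryl acetal can ionise only to the O-aryl oxocarbenium ion, while slow addition of 7 at low temperature keeps enol ether protonation and oligomerisation in check.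

**Step 4**
Reactants: 10; 2 (3 equiv, excess recovered)
Product: 12 (2R,3R)-3,5,7-tris(benzyloxy)-2-[4-(benzyloxy)phenyl]-8-{(2S,4R)-7-(benzyloxy)-2-[4-(benzyloxy)phenyl]chroman-4-yl}chromane, via flavan-4-yl cation 11 (not isolated)
Conditions: TMSOTf (0.2 equiv), 4 Å MS, CH2Cl2, −78 → −40 °C; Et3N quench
Reagents that add atoms: none
Why: Lewis-acid-promoted SN1 Friedel–Crafts alkylation (the interflavan coupling of proanthocyanidin synthesis): both C4 epimers of 10 ionise to the same p-benzyloxy-stabilised benzylic cation 11, which the phloroglucinol-type ring of 2 captures through C8 by axial attack on the half-chair of ring C anti to the pseudo-equatorial C2 aryl group, so C4 (R) is set trans to C2 under substrate control.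

**Step 5**
Reactants: 12
Product: 13 (2R,3R)-8-[(2S,4R)-7-hydroxy-2-(4-hydroxyphenyl)chroman-4-yl]-2-(4-hydroxyphenyl)chromane-3,5,7-triol (target)
Conditions: H2 (1 atm), Pd(OH)2/C, THF/MeOH 1:1, rt
Reagents that add atoms: none
Why: Heterogeneous hydrogenolysis cleaves the six O-benzyl ethers, whose primary benzylic C–O bonds react far faster than the ring-embedded secondary C2–O1 bonds, so the four stereocenters are untouched.

**Compound list**
1 | (−)-epiafzelechin, (2R,3R)-2-(4-hydroxyphenyl)chromane-3,5,7-triol | Oc1cc(O)c2c(c1)O[C@H](c1ccc(O)cc1)[C@H](O)C2 | starting material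
2 | (2R,3R)-3,5,7-tris(benzyloxy)-2-[4-(benzyloxy)phenyl]chromane | O(Cc3ccccc3)c1cc(OCc3ccccc3)c2c(c1)O[C@H](c1ccc(OCc3ccccc3)cc1)[C@H](OCc1ccccc1)C2 | intermediate
3 | 4-(benzyloxy)benzaldehyde | O=Cc1ccc(OCc2ccccc2)cc1 | starting material
4 | 3-(benzyloxy)phenol | Oc1cccc(OCc2ccccc2)c1 | starting material
5 | 4-(benzyloxy)benzal chloride, 1-(benzyloxy)-4-(dichloromethyl)benzene | ClC(Cl)c1ccc(OCc2ccccc2)cc1 | intermediate (not isolated)
6 | 4-(benzyloxy)benzaldehyde bis[3-(benzyloxy)phenyl] acetal | C(Oc1cccc(OCc2ccccc2)c1)(Oc1cccc(OCc2ccccc2)c1)c1ccc(OCc2ccccc2)cc1 | intermediate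
7 | ethyl vinyl ether | C=COCC | starting material
8 | (E)-[4-(benzyloxy)benzylidene][3-(benzyloxy)phenyl]oxonium ion (ion pair with the catalyst anion) | C(c1ccccc1)Oc1ccc(/C=[O+]/c2cccc(OCc3ccccc3)c2)cc1 | intermediate (not isolated)
9 | (S)-configured ethoxycarbenium ion EtO+=CH–CH2–CH(OAr)Ar' formed by the C2–C3 bond | CC[O+]=CC[C@H](Oc1cccc(OCc2ccccc2)c1)c1ccc(OCc2ccccc2)cc1 | intermediate (not isolated)
10 | (2S)-7-(benzyloxy)-2-[4-(benzyloxy)phenyl]-4-ethoxychromane, both C4 epimers | c1ccccc1COc1ccc([C@@H]2CC(OCC)c3ccc(OCc4ccccc4)cc3O2)cc1 | intermediate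
11 | (2S)-7-(benzyloxy)-2-[4-(benzyloxy)phenyl]chroman-4-yl cation | c1ccccc1COc1ccc([C@@H]2C[CH+]c3ccc(OCc4ccccc4)cc3O2)cc1 | intermediate (not isolated)
12 | hexa-O-benzyl dimer, upper unit (2S,4R), lower unit (2R,3R), linked C4→C8 | O(Cc5ccccc5)c1ccc([C@@H]2C[C@@H](c3c(OCc5ccccc5)cc(OCc5ccccc5)c4c3O[C@H](c3ccc(OCc5ccccc5)cc3)[C@H](OCc3ccccc3)C4)c3ccc(OCc5ccccc5)cc3O2)cc1 | intermediate
13 | (2R,3R)-8-[(2S,4R)-7-hydroxy-2-(4-hydroxyphenyl)chroman-4-yl]-2-(4-hydroxyphenyl)chromane-3,5,7-triol | Oc1ccc([C@@H]2C[C@@H](c3c(O)cc(O)c4c3O[C@H](c3ccc(O)cc3)[C@H](O)C4)c3ccc(O)cc3O2)cc1 | target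

**Step count.** Total: 5 steps. Longest linear sequence: 4 steps (2 → 3 → 4 → 5).

**Steps most likely to fail**

1. Step 3 (the labelled step). Enantiofacial discrimination inside the ion pair may be poor, or acid-induced oligomerisation of the enol ether may outrun the cycloaddition. The fallback uses known chemistry, sets out from 3 and returns at 10. Claisen–Schmidt condensation of 3 with purchased 1-[4-(benzyloxy)-2-hydroxyphenyl]ethan-1-one F1 (KOH, EtOH) gives (E)-1-[4-(benzyloxy)-2-hydroxyphenyl]-3-[4-(benzyloxy)phenyl]prop-2-en-1-one F2. Oxa-Michael ring closure (NaOAc, EtOH, reflux) gives racemic 7-(benzyloxy)-2-[4-(benzyloxy)phenyl]chroman-4-one F3. Asymmetric transfer hydrogenation under kinetic resolution (RuCl[(S,S)-TsDPEN](p-cymene), HCO2H/Et3N) is expected to reduce only the (2S)-ketone, giving cis-(2S,4S)-7-(benzyloxy)-2-[4-(benzyloxy)phenyl]chroman-4-ol F4, which is separated from the unreacted (2R)-ketone. Acid-catalysed etherification of F4 (EtOH, PPTS) then gives 10.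

2. Step 4. Cation 11 may be consumed by competing processes: attack through C6 of 2, self-condensation with ring A of a second molecule of 10, or loss of a proton to the flav-3-ene. Anti selectivity may also erode if ionisation needs higher temperature. The fallback changes the leaving group and the mode of activation; it sets out from 10 and returns at 12. Thiolysis of 10 (BnSH, PPTS, CH2Cl2) gives (2S)-7-(benzyloxy)-2-[4-(benzyloxy)phenyl]-4-(benzylsulfanyl)chromane F5. Thiophilic activation of F5 with AgBF4 in THF at low temperature in the presence of 2, with no strong Lewis acid, then gives 12.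

3. Step 2. The highly ionisable benzal chloride 5 may hydrolyse or self-condense, and the ambident phenoxide may alkylate on carbon. The fallback reaches the same oxocarbenium ion by oxidation; it sets out from 3 and 4 and returns at 6. Reduction of 3 (NaBH4, MeOH) gives [4-(benzyloxy)phenyl]methanol F6. Mitsunobu etherification of F6 with 4 (PPh3, DIAD, THF) gives 1-(benzyloxy)-3-{[4-(benzyloxy)benzyl]oxy}benzene F7. DDQ oxidation of the p-alkoxybenzylic C–H bond of F7 in the presence of 4 (4 Å MS, CH2Cl2) then traps the oxocarbenium ion as acetal 6.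

**Further compounds**
F1 | step 3 | 1-[4-(benzyloxy)-2-hydroxyphenyl]ethan-1-one (purchased for the fallback) | CC(=O)c1ccc(OCc2ccccc2)cc1O
F2 | step 3 | (E)-1-[4-(benzyloxy)-2-hydroxyphenyl]-3-[4-(benzyloxy)phenyl]prop-2-en-1-one | O=C(/C=C/c1ccc(OCc2ccccc2)cc1)c1ccc(OCc2ccccc2)cc1O
F3 | step 3 | racemic 7-(benzyloxy)-2-[4-(benzyloxy)phenyl]chroman-4-one | O=C1CC(c2ccc(OCc3ccccc3)cc2)Oc2cc(OCc3ccccc3)ccc12
F4 | step 3 | (2S,4S)-7-(benzyloxy)-2-[4-(benzyloxy)phenyl]chroman-4-ol | c1ccccc1COc1ccc([C@@H]2C[C@H](O)c3ccc(OCc4ccccc4)cc3O2)cc1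
F5 | step 4 | (2S)-7-(benzyloxy)-2-[4-(benzyloxy)phenyl]-4-(benzylsulfanyl)chromane, both C4 epimers | c1ccccc1COc1ccc([C@@H]2CC(SCc3ccccc3)c3ccc(OCc4ccccc4)cc3O2)cc1
F6 | step 2 | [4-(benzyloxy)phenyl]methanol | OCc1ccc(OCc2ccccc2)cc1
F7 | step 2 | 1-(benzyloxy)-3-{[4-(benzyloxy)benzyl]oxy}benzene | c1ccccc1COc1ccc(COc2cccc(OCc3ccccc3)c2)cc1
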